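## Retrosynthetic overview

1. Target 24 ⇐ methyl ester 23 (carboxylesterase hydrolysis) ⇐ bis-silyl ether 22 ⇐ Stille coupling (heptenyl) and cross-metathesis (enoate side chain) on bromoenone 14.
2. 14 ⇐ retro-Diels–Alder of the norbornene-masked tricycle 13; cyclopentadiene serves as a removable mask and as the stereocontrol element.
3. On the tricycle every group enters from the convex face: C–Br (enolate bromination), endo C–OH (hydroxyl-directed reduction), CH2OH (aldol with formaldehyde), oxirane (nucleophilic epoxidation).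
4. Tricycle 7 ⇐ catalytic asymmetric Diels–Alder of 2-allyl-1,4-benzoquinone 5 with cyclopentadiene 6; 5 ⇐ 4-methoxyphenol by O-allylation, Claisen rearrangement and oxidation.
5. Ring order: the six-membered carbocycle is the arene ring of 1; the norbornene bicycle is formed in step 4 and removed in step 10; the oxirane is formed in step 5.

Assumption: the target is built exactly as drawn, i.e. (1S,5R,6S) with the secondary hydroxyl trans to the oxirane oxygen; the facial sense of the step 4 catalyst is taken from the α-C–H···O binding model, and the catalyst enantiomer is chosen to deliver adduct 7.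

TBS = tert-butyldimethylsilyl. Tricycle locants: C3 and C6 are the carbonyl carbons, C4 and C5 the oxirane carbons, C2 and C7 the ring-fusion carbons, C9=C10 the bridge alkene.

## Route

Step 1
Reactants: 1 4-methoxyphenol; 2 allyl bromide
Product: 3 1-(allyloxy)-4-methoxybenzene
Conditions: K2CO3, acetone, reflux
Reagents that add atoms: none
Why: Williamson ether synthesis (SN2 of the phenoxide on the allylic bromide) is clean for a simple phenol and creates no stereocenter.

Step 2
Reactants: 3 1-(allyloxy)-4-methoxybenzene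
Product: 4 2-allyl-4-methoxyphenol
Conditions: N,N-diethylaniline, 200 °C
Reagents that add atoms: none
Why: Aromatic Claisen rearrangement ([3,3]-sigmatropic shift, then tautomerisation) moves the allyl group to the ortho carbon, the only outcome possible for this symmetric ether.

Step 3
Reactants: 4 2-allyl-4-methoxyphenol
Product: 5 2-allyl-1,4-benzoquinone
Conditions: PhI(OAc)2, MeCN/H2O (2:1), 0 °C
Reagents that add atoms: water, O
Why: Hypervalent-iodine oxidative demethylation of a p-methoxyphenol (water attacks the para carbon, methanol leaves) gives the p-quinone without touching the allyl group.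

Step 4
Reactants: 5 2-allyl-1,4-benzoquinone; 6 cyclopentadiene
Product: 7 (1R,2S,7R,8S)-4-allyltricyclo[6.2.1.0^2,7]undeca-4,9-diene-3,6-dione (endo adduct)
Conditions: 20 mol % 3,3-diphenyl-1-(o-tolyl)tetrahydro-1H,3H-pyrrolo[1,2-c][1,3,2]oxazaborole·HNTf2 of the handedness that delivers (1R,2S,7R,8S)-7, CH2Cl2, −95 → −78 °C
Reagents that add atoms: none
Why: In this catalytic asymmetric Diels–Alder reaction the cationic oxazaborolidine binds the more basic, unhindered carbonyl remote from the allyl group, and the diene adds endo to the unsubstituted C=C on the open face, setting all four stereocenters (C1, C2, C7, C8) at once.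

Step 5
Reactants: 7 endo adduct
Product: 8 (1R,2S,4S,5R,7R,8S)-4-allyl-4,5-epoxytricyclo[6.2.1.0^2,7]undec-9-ene-3,6-dione (oxirane exo, anti to the C9=C10 bridge)
Conditions: 30% aq. H2O2, Na2CO3, acetone, 0 °C
Reagents that add atoms: hydrogen peroxide, OO
Why: Weitz–Scheffer nucleophilic epoxidation attacks only the electron-poor enedione C=C and only from the convex face, because the concave face is covered by the norbornene bridge; this sets both oxirane stereocenters by substrate control.

Step 6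
Reactants: 8 exo epoxy dione
Product: 9 (1R,2S,4S,5R,7R,8S)-4-allyl-4,5-epoxy-7-(hydroxymethyl)tricyclo[6.2.1.0^2,7]undec-9-ene-3,6-dione (CH2OH exo)
Conditions: 37% aq. CH2O (1.2 equiv), DBU (0.2 equiv), THF, 0 °C
Reagents that add atoms: formaldehyde, C=O
Why: DBU-mediated aldol hydroxymethylation is expected at the ring-fusion carbon α to C6, the carbonyl not buttressed by the fully substituted allyl-bearing oxirane carbon, with formaldehyde entering exo so that the cis ring fusion is kept.

Step 7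
Reactants: 9 hydroxymethyl epoxy dione
Product: 10 (1R,2S,4S,5S,6R,7R,8S)-4-allyl-4,5-epoxy-6-hydroxy-7-(hydroxymethyl)tricyclo[6.2.1.0^2,7]undec-9-en-3-one (6-OH endo)
Conditions: Me4NBH(OAc)3, MeCN/AcOH, −30 → 0 °C
Reagents that add atoms: none
Why: In this Evans–Saksena hydroxyl-directed reduction the exo CH2O-bound acetoxyborohydride delivers hydride only to the β-carbonyl (C6) and only from the convex face, giving the endo carbinol trans to the oxirane oxygen and leaving the C3 ketone untouched.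

Step 8
Reactants: 10 diol ketone
Product: 11 (1R,2S,4S,5S,6R,7R,8S)-4-allyl-6-(TBSO)-7-(TBSOCH2)-4,5-epoxytricyclo[6.2.1.0^2,7]undec-9-en-3-one
Conditions: TBSOTf, 2,6-lutidine, CH2Cl2, −78 → 0 °C
Reagents that add atoms: tert-butyldimethylsilyl triflate, CC(C)(C)[Si](C)(C)OS(=O)(=O)C(F)(F)F
Why: Silyl triflate with a hindered base silylates both the primary and the hindered endo secondary alcohol, which blocks Payne rearrangement and retro-aldol in the basic step that follows.

Step 9
Reactants: 11 bis-silyl ether ketone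
Product: 13 (1R,2R,4S,5S,6R,7R,8S)-4-allyl-2-bromo-6-(TBSO)-7-(TBSOCH2)-4,5-epoxytricyclo[6.2.1.0^2,7]undec-9-en-3-one, via potassium enolate 12 (not isolated)
Conditions: KN(SiMe3)2, THF, −78 → −40 °C; then BrCl2C–CCl2Br, −78 °C
Reagents that add atoms: 1,2-dibromotetrachloroethane, BrC(Cl)(Cl)C(Cl)(Cl)Br
Why: C2–H is the only enolisable position left, so enolate bromination with a mild Br+ donor is regiospecific and must occur exo because endo attack would force a trans ring fusion.

Step 10
Reactants: 13 tricyclic bromo ketone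
Product: 14 (1S,5R,6S)-1-allyl-3-bromo-5-(TBSO)-4-(TBSOCH2)-7-oxabicyclo[4.1.0]hept-3-en-2-one
Conditions: Ph2O (degassed, 0.01 M), 230 °C, 20 min
Reagents that add atoms: none
Why: Retro-Diels–Alder cycloreversion is driven by loss of volatile cyclopentadiene, relief of strain at the two quaternary ring-fusion carbons and formation of the conjugated bromoenone; the oxirane and carbinol stereocenters are not involved.

Step 11
Reactants: 14 bromoenone; 15 methyl methacrylate
Product: 16 methyl (E)-4-[(1S,5R,6S)-3-bromo-5-(TBSO)-4-(TBSOCH2)-2-oxo-7-oxabicyclo[4.1.0]hept-3-en-1-yl]-2-methylbut-2-enoate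
Conditions: second-generation Hoveyda–Grubbs catalyst (H2IMes)Cl2Ru=CH(C6H4-2-OiPr) (10 mol %), 15 (10 equiv), CH2Cl2, 40 °C
Reagents that add atoms: none
Why: Olefin cross-metathesis of the terminal allyl group with a 1,1-disubstituted acrylate gives the thermodynamically favoured (E)-trisubstituted enoate, while the tetrasubstituted bromoenone alkene is inert to the ruthenium carbene.

Step 12
Reactants: 17 1-heptyne
Product: 19 (E)-1-iodohept-1-ene, via (E)-hept-1-enylzirconocene chloride 18 (not isolated)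
Conditions: Cp2Zr(H)Cl, THF, rt; then I2, 0 °C
Reagents that add atoms: iodine, II
Why: Hydrozirconation (Schwartz) is a syn, anti-Markovnikov addition, and iodinolysis of the C–Zr bond proceeds with retention, giving the geometrically pure E iodide.

Step 13
Reactants: 19 (E)-1-iodohept-1-ene
Product: 21 (E)-tributyl(hept-1-enyl)stannane, via (E)-hept-1-enyllithium 20 (not isolated)
Conditions: t-BuLi (2.1 equiv), Et2O, −78 °C; then Bu3SnCl, −78 °C → rt
Reagents that add atoms: tributyltin chloride, CCCC[Sn](Cl)(CCCC)CCCC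
Why: Lithium–iodine exchange and stannylation of the configurationally stable alkenyllithium both proceed with retention of the E geometry.

Step 14
Reactants: 16 bromoenone enoate; 21 (E)-tributyl(hept-1-enyl)stannane
Product: 22 methyl (E)-4-[(1S,5R,6S)-5-(TBSO)-4-(TBSOCH2)-3-[(E)-hept-1-enyl]-2-oxo-7-oxabicyclo[4.1.0]hept-3-en-1-yl]-2-methylbut-2-enoate
Conditions: Pd2(dba)3 (5 mol %), AsPh3 (20 mol %), toluene, 80 °C
Reagents that add atoms: none
Why: Stille coupling of an α-bromoenone with an alkenylstannane runs under neutral conditions with retention of both alkene geometries, so the base-sensitive epoxy ketone is not exposed to base.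

Step 15
Reactants: 22 bis-silyl ether
Product: 23 methyl (E)-4-[(1S,5R,6S)-3-[(E)-hept-1-enyl]-5-hydroxy-4-(hydroxymethyl)-2-oxo-7-oxabicyclo[4.1.0]hept-3-en-1-yl]-2-methylbut-2-enoate
Conditions: HF·pyridine, pyridine/THF, 0 °C → rt
Reagents that add atoms: none
Why: Buffered fluoride desilylation removes both silyl ethers under mildly acidic conditions that avoid the alkoxide-driven Payne rearrangement of the trans-epoxy alcohol.

Step 16
Reactants: 23 dihydroxy methyl ester
Product: 24 (E)-4-[(1S,5R,6S)-3-[(E)-hept-1-enyl]-5-hydroxy-4-(hydroxymethyl)-2-oxo-7-oxabicyclo[4.1.0]hept-3-en-1-yl]-2-methylbut-2-enoic acid (target)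
Conditions: pig liver esterase (a carboxylesterase, serine hydrolase class), 0.1 M phosphate buffer pH 7.2/acetone 9:1, 30 °C, pH-stat; then acidify to pH 4
Reagents that add atoms: water, O
Why: Enzymatic ester hydrolysis by a carboxylesterase (an enzyme class known to accept methacrylate-type methyl esters) frees the acid at neutral pH, where the epoxy ketone, the trans-epoxy alcohol and the vinylogously acidic C5–H are all stable, unlike under saponification.

## Compound list

1 | 4-methoxyphenol | COc1ccc(O)cc1 | starting material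
2 | allyl bromide | C=CCBr | starting material
3 | 1-(allyloxy)-4-methoxybenzene | C=CCOc1ccc(OC)cc1 | intermediate
4 | 2-allyl-4-methoxyphenol | C=CCc1cc(OC)ccc1O | intermediate
5 | 2-allyl-1,4-benzoquinone | C=CCC1=CC(=O)C=CC1=O | intermediate
6 | cyclopentadiene (freshly cracked) | C1=CCC=C1 | starting material
7 | (1R,2S,7R,8S)-4-allyltricyclo[6.2.1.0^2,7]undeca-4,9-diene-3,6-dione, endo adduct | O=C1C(CC=C)=CC(=O)[C@H]2[C@@H]1[C@H]3C=C[C@@H]2C3 | intermediate
8 | (1R,2S,4S,5R,7R,8S)-4-allyl-4,5-epoxytricyclo[6.2.1.0^2,7]undec-9-ene-3,6-dione, oxirane exo | O=C1[C@@]2(CC=C)O[C@H]2C(=O)[C@H]3[C@@H]1[C@H]4C=C[C@@H]3C4 | intermediate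
9 | (1R,2S,4S,5R,7R,8S)-4-allyl-4,5-epoxy-7-(hydroxymethyl)tricyclo[6.2.1.0^2,7]undec-9-ene-3,6-dione, CH2OH exo | O=C1[C@@]2(CC=C)O[C@H]2C(=O)[C@@]3(CO)[C@@H]1[C@H]4C=C[C@@H]3C4 | intermediate
10 | (1R,2S,4S,5S,6R,7R,8S)-4-allyl-4,5-epoxy-6-hydroxy-7-(hydroxymethyl)tricyclo[6.2.1.0^2,7]undec-9-en-3-one, 6-OH endo and trans to the oxirane oxygen | O=C1[C@@]2(CC=C)O[C@H]2[C@H](O)[C@@]3(CO)[C@@H]1[C@H]4C=C[C@@H]3C4 | intermediate
11 | (1R,2S,4S,5S,6R,7R,8S)-4-allyl-6-(tert-butyldimethylsilyloxy)-7-[(tert-butyldimethylsilyloxy)methyl]-4,5-epoxytricyclo[6.2.1.0^2,7]undec-9-en-3-one | O=C1[C@@]2(CC=C)O[C@H]2[C@H](O[Si](C)(C)C(C)(C)C)[C@@]3(CO[Si](C)(C)C(C)(C)C)[C@@H]1[C@H]4C=C[C@@H]3C4 | intermediate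
12 | potassium enolate of 11 (C2=C3–OK), not isolated | [K+].[O-]C=1[C@@]2(CC=C)O[C@H]2[C@H](O[Si](C)(C)C(C)(C)C)[C@@]3(CO[Si](C)(C)C(C)(C)C)C1[C@H]4C=C[C@@H]3C4 | intermediate
13 | (1R,2R,4S,5S,6R,7R,8S)-4-allyl-2-bromo-6-(tert-butyldimethylsilyloxy)-7-[(tert-butyldimethylsilyloxy)methyl]-4,5-epoxytricyclo[6.2.1.0^2,7]undec-9-en-3-one, Br exo | O=C1[C@@]2(CC=C)O[C@H]2[C@H](O[Si](C)(C)C(C)(C)C)[C@@]3(CO[Si](C)(C)C(C)(C)C)[C@]1(Br)[C@H]4C=C[C@@H]3C4 | intermediate
14 | (1S,5R,6S)-1-allyl-3-bromo-5-(tert-butyldimethylsilyloxy)-4-[(tert-butyldimethylsilyloxy)methyl]-7-oxabicyclo[4.1.0]hept-3-en-2-one | BrC1=C(CO[Si](C)(C)C(C)(C)C)[C@@H](O[Si](C)(C)C(C)(C)C)[C@@H]2O[C@]2(CC=C)C1=O | intermediate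
15 | methyl methacrylate | C=C(C)C(=O)OC | starting material
16 | methyl (E)-4-[(1S,5R,6S)-3-bromo-5-(tert-butyldimethylsilyloxy)-4-[(tert-butyldimethylsilyloxy)methyl]-2-oxo-7-oxabicyclo[4.1.0]hept-3-en-1-yl]-2-methylbut-2-enoate | BrC1=C(CO[Si](C)(C)C(C)(C)C)[C@@H](O[Si](C)(C)C(C)(C)C)[C@@H]2O[C@]2(C/C=C(\C)C(=O)OC)C1=O | intermediate
17 | 1-heptyne | CCCCCC#C | starting material
18 | (E)-hept-1-enylzirconocene chloride, not isolated (cyclopentadienyl rings drawn σ-bonded) | CCCCC/C=C/[Zr](Cl)(C1C=CC=C1)C1C=CC=C1 | intermediate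
19 | (E)-1-iodohept-1-ene | CCCCC/C=C/I | intermediate
20 | (E)-hept-1-enyllithium, not isolated | CCCCC/C=C/[Li] | intermediate
21 | (E)-tributyl(hept-1-enyl)stannane | CCCCC/C=C/[Sn](CCCC)(CCCC)CCCC | intermediate
22 | methyl (E)-4-[(1S,5R,6S)-5-(tert-butyldimethylsilyloxy)-4-[(tert-butyldimethylsilyloxy)methyl]-3-[(E)-hept-1-enyl]-2-oxo-7-oxabicyclo[4.1.0]hept-3-en-1-yl]-2-methylbut-2-enoate | CCCCC/C=C/C1=C(CO[Si](C)(C)C(C)(C)C)[C@@H](O[Si](C)(C)C(C)(C)C)[C@@H]2O[C@]2(C/C=C(\C)C(=O)OC)C1=O | intermediate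
23 | methyl (E)-4-[(1S,5R,6S)-3-[(E)-hept-1-enyl]-5-hydroxy-4-(hydroxymethyl)-2-oxo-7-oxabicyclo[4.1.0]hept-3-en-1-yl]-2-methylbut-2-enoate | CCCCC/C=C/C1=C(CO)[C@@H](O)[C@@H]2O[C@]2(C/C=C(\C)C(=O)OC)C1=O | intermediate
24 | (E)-4-[(1S,5R,6S)-3-[(E)-hept-1-enyl]-5-hydroxy-4-(hydroxymethyl)-2-oxo-7-oxabicyclo[4.1.0]hept-3-en-1-yl]-2-methylbut-2-enoic acid (CNP0332048.4; constitution of ambuic acid) | CCCCC/C=C/C1=C(CO)[C@@H](O)[C@@H]2O[C@]2(C/C=C(\C)C(=O)O)C1=O | target

## Summary

Total step count: 16. Longest linear sequence: 14 steps (steps 1–11 and 14–16); steps 12–13 make the stannane.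

## Steps most likely to fail

**Step 6 (site of hydroxymethylation).** The two ring-fusion α-positions differ only through the remote allyl group, so a mixture with the C2 isomer is possible. The aldol is reversible, so the wrong isomer can be returned to 8 with DBU, but selectivity may stay modest. The fallback fixes the regiochemistry by connectivity: the carbonyl that must not enolise is carried as a dimethyl ketal. It sets out from cyclopentadiene 6 (quinone 5 is replaced by a new dienophile) and comes back at diol 10. Commercial 3-bromo-4-methoxyphenol is allylated with allyltributylstannane (Pd(PPh3)4, toluene, 100 °C) to 3-allyl-4-methoxyphenol F1. PhI(OAc)2 in MeOH at 0 °C turns it into the quinone monoketal 3-allyl-4,4-dimethoxycyclohexa-2,5-dien-1-one F2. The catalyst of step 4, used here as the enantiomer that leads to F3, adds 6 endo to the unsubstituted enone bond to give the C3 dimethyl ketal of adduct 7 F3. t-BuOOH/DBU epoxidises the remaining enone from the convex face to the C3 dimethyl ketal of epoxy dione 8 F4. DBU/formalin can then react only at the single enolisable ring-fusion carbon, giving the C3 dimethyl ketal of hydroxymethyl dione 9 F5. Me4NBH(OAc)3 reduces the only ketone to the C3 dimethyl ketal of diol 10 F6, and montmorillonite K-10 in wet CH2Cl2 unmasks the ketone to return 10.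

**Step 10 (thermal cycloreversion of a tertiary α-bromo ketone).** Loss of HBr or radical C–Br cleavage may compete at 230 °C. The fallback moves the cycloreversion in front of the halogenation; it sets out from bis-silyl ether 11 and comes back at diene 22. Compound 11 is thermolysed (Ph2O, 250 °C) to (1S,5R,6S)-1-allyl-5-(TBSO)-4-(TBSOCH2)-7-oxabicyclo[4.1.0]hept-3-en-2-one F7. Johnson α-iodination (I2, pyridine, DMAP cat., CH2Cl2) gives the 3-iodo enone F8. Cross-metathesis with 15 under the conditions of step 11 gives the iodo analogue of 16 F9, whose C–I bond undergoes the Stille coupling of step 14 with 21 to give 22.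

**Step 16 (acceptance of the α-methyl-α,β-unsaturated ester by the esterase).** Hydrolysis may be too slow to be useful. The fallback makes the acid by oxidation instead of hydrolysis; it sets out from bromoenone 14 and comes back at target 24. Cross-metathesis of 14 with methacrolein (same ruthenium catalyst) gives the (E)-enal analogue of 16 F10. Stille coupling with 21 gives the dienyl enal analogue of 22 F11. HF·pyridine gives the dihydroxy enal F12, and Pinnick oxidation (NaClO2, NaH2PO4, 2-methyl-2-butene, t-BuOH/H2O, 0 °C) converts the enal into 24 without base.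

## Further compounds

F1 | step 6 | 3-allyl-4-methoxyphenol | C=CCc1cc(O)ccc1OC
F2 | step 6 | 3-allyl-4,4-dimethoxycyclohexa-2,5-dien-1-one | O=C1C=C(CC=C)C(OC)(OC)C=C1
F3 | step 6 | C3 dimethyl ketal of adduct 7 (endo, same skeleton configuration) | COC1(OC)C(CC=C)=CC(=O)[C@H]2[C@@H]1[C@H]3C=C[C@@H]2C3
F4 | step 6 | C3 dimethyl ketal of epoxy dione 8 (oxirane exo) | COC1(OC)[C@@]2(CC=C)O[C@H]2C(=O)[C@H]3[C@@H]1[C@H]4C=C[C@@H]3C4
F5 | step 6 | C3 dimethyl ketal of hydroxymethyl dione 9 | COC1(OC)[C@@]2(CC=C)O[C@H]2C(=O)[C@@]3(CO)[C@@H]1[C@H]4C=C[C@@H]3C4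
F6 | step 6 | C3 dimethyl ketal of diol 10 | COC1(OC)[C@@]2(CC=C)O[C@H]2[C@H](O)[C@@]3(CO)[C@@H]1[C@H]4C=C[C@@H]3C4
F7 | step 10 | (1S,5R,6S)-1-allyl-5-(tert-butyldimethylsilyloxy)-4-[(tert-butyldimethylsilyloxy)methyl]-7-oxabicyclo[4.1.0]hept-3-en-2-one | C1=C(CO[Si](C)(C)C(C)(C)C)[C@@H](O[Si](C)(C)C(C)(C)C)[C@@H]2O[C@]2(CC=C)C1=O
F8 | step 10 | (1S,5R,6S)-1-allyl-3-iodo-5-(tert-butyldimethylsilyloxy)-4-[(tert-butyldimethylsilyloxy)methyl]-7-oxabicyclo[4.1.0]hept-3-en-2-one | IC1=C(CO[Si](C)(C)C(C)(C)C)[C@@H](O[Si](C)(C)C(C)(C)C)[C@@H]2O[C@]2(CC=C)C1=O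
F9 | step 10 | methyl (E)-4-[(1S,5R,6S)-3-iodo-5-(tert-butyldimethylsilyloxy)-4-[(tert-butyldimethylsilyloxy)methyl]-2-oxo-7-oxabicyclo[4.1.0]hept-3-en-1-yl]-2-methylbut-2-enoate | IC1=C(CO[Si](C)(C)C(C)(C)C)[C@@H](O[Si](C)(C)C(C)(C)C)[C@@H]2O[C@]2(C/C=C(\C)C(=O)OC)C1=O
F10 | step 16 | (E)-4-[(1S,5R,6S)-3-bromo-5-(tert-butyldimethylsilyloxy)-4-[(tert-butyldimethylsilyloxy)methyl]-2-oxo-7-oxabicyclo[4.1.0]hept-3-en-1-yl]-2-methylbut-2-enal | BrC1=C(CO[Si](C)(C)C(C)(C)C)[C@@H](O[Si](C)(C)C(C)(C)C)[C@@H]2O[C@]2(C/C=C(\C)C=O)C1=O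
F11 | step 16 | (E)-4-[(1S,5R,6S)-5-(tert-butyldimethylsilyloxy)-4-[(tert-butyldimethylsilyloxy)methyl]-3-[(E)-hept-1-enyl]-2-oxo-7-oxabicyclo[4.1.0]hept-3-en-1-yl]-2-methylbut-2-enal | CCCCC/C=C/C1=C(CO[Si](C)(C)C(C)(C)C)[C@@H](O[Si](C)(C)C(C)(C)C)[C@@H]2O[C@]2(C/C=C(\C)C=O)C1=O
F12 | step 16 | (E)-4-[(1S,5R,6S)-3-[(E)-hept-1-enyl]-5-hydroxy-4-(hydroxymethyl)-2-oxo-7-oxabicyclo[4.1.0]hept-3-en-1-yl]-2-methylbut-2-enal | CCCCC/C=C/C1=C(CO)[C@@H](O)[C@@H]2O[C@]2(C/C=C(\C)C=O)C1=O
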